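**Plan**

1. Retrosynthesis: after removal of two MOM groups, ring C is cut at O1–C8a and C4–C4a in one stroke. This gives a fully substituted ring A aryne (stored as 2-silylaryl triflate 15) and the O1–C2–C3–C4 chain as β-silyloxy ester 20. Triflate 15 is cut back through O-geranylation, triflate/C-silyl installation, bromination and C-geranylation to 3,5-bis(benzyloxy)phenol; ester 20 goes back to 4′-hydroxyacetophenone.
2. Enabling feature: O1 and the C4 carbonyl sit on adjacent ring A carbons (C8a and C4a). These two carbons are flanked unequally, by the C5 oxygen on one side and the C8 alkyl chain on the other, so a polarised aryne can take up the alkoxide oxygen and the ester carbon of one O–C2–C3–C4(=O) chain in a single orientation.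
3. Forward: ring A is dressed first (steps 1–8), the side piece is made in steps 9–12, ring C is closed onto ring A in step 13, and step 14 frees the 5- and 4′-hydroxyls.
4. Stereochemistry: the single stereocenter (C2, S) is set by asymmetric transfer hydrogenation in step 11 and carried through; no bond to it is made or broken afterwards.

Key step: step 13

Remarks: geranyl = (2E)-3,7-dimethylocta-2,6-dien-1-yl throughout. Flavanone numbering is used (ring A = benzo ring, ring C = pyranone ring). Compounds 1 and 16, geranyl bromide and 1-bromo-4-(methoxymethoxy)benzene are assumed to be commercial. Compounds 15 and 20 are assumed to be used soon after preparation.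

**Route**

Step 1
Reactants: 1 3,5-bis(benzyloxy)phenol
Product: 2 1,3-bis(benzyloxy)-5-(methoxymethoxy)benzene
Conditions: MOMCl, i-Pr2NEt, CH2Cl2, 0 °C to rt
Reagents that add atoms: chloromethyl methyl ether, COCCl
Why: O-alkylation of the only free phenol (MOM protection) marks the oxygen that becomes O5 of the flavanone.

Step 2
Reactants: 2 1,3-bis(benzyloxy)-5-(methoxymethoxy)benzene
Product: 3 5-(methoxymethoxy)benzene-1,3-diol
Conditions: H2 (1 atm), 10% Pd/C, EtOAc–MeOH, rt
Reagents that add atoms: none
Why: Hydrogenolysis of both benzyl ethers leaves the MOM acetal untouched and is placed before any alkene enters the molecule.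

Step 3
Reactants: 3 5-(methoxymethoxy)benzene-1,3-diol
Product: 4 5-(methoxymethoxy)-1,3-phenylene bis(N,N-diethylcarbamate)
Conditions: Et2NCOCl (2.4 equiv), K2CO3, MeCN, reflux
Reagents that add atoms: N,N-diethylcarbamoyl chloride, CCN(CC)C(=O)Cl
Why: O-carbamoylation of both phenols installs two strong directing groups for the metalation that follows.

Step 4
Reactants: 4 5-(methoxymethoxy)-1,3-phenylene bis(N,N-diethylcarbamate)
Product: 7 2-geranyl-5-(methoxymethoxy)-1,3-phenylene bis(N,N-diethylcarbamate), via aryllithium 5 (not isolated), via arylcopper 6 (not isolated)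
Conditions: s-BuLi, TMEDA, THF, −78 °C; CuI; geranyl bromide, −78 to −20 °C
Reagents that add atoms: geranyl bromide, CC(C)=CCC/C(C)=C/CBr
Why: Directed ortho metalation should occur at the ring position flanked by the two carbamates (cooperative complexation), and the arylcopper should couple at the unhindered allylic terminus of geranyl bromide with retention of the E alkene.

Step 5
Reactants: 7 2-geranyl-5-(methoxymethoxy)-1,3-phenylene bis(N,N-diethylcarbamate)
Product: 8 2-geranyl-5-(methoxymethoxy)benzene-1,3-diol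
Conditions: LiAlH4, THF, 0 °C to rt; aqueous Rochelle salt work-up
Reagents that add atoms: none
Why: Reductive cleavage of aryl carbamates by hydride frees both phenols while the MOM acetal and the isolated alkenes are inert.

Step 6
Reactants: 8 2-geranyl-5-(methoxymethoxy)benzene-1,3-diol
Product: 9 4-bromo-2-geranyl-5-(methoxymethoxy)benzene-1,3-diol
Conditions: NBS (1.0 equiv), CH2Cl2, −78 °C
Reagents that add atoms: N-bromosuccinimide, O=C1CCC(=O)N1Br
Why: Electrophilic aromatic bromination of the phloroglucinol-type ring should outrun reaction at the trisubstituted alkenes, and the two open ring positions are equivalent by symmetry, so one monobromide is expected.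

Step 7
Reactants: 9 4-bromo-2-geranyl-5-(methoxymethoxy)benzene-1,3-diol
Product: 14 2-geranyl-3-hydroxy-5-(methoxymethoxy)-6-(trimethylsilyl)phenyl trifluoromethanesulfonate, via bis(trimethylsilyl) ether 10 (not isolated), via aryllithium 11 (not isolated), via lithium phenoxide 12 (not isolated), via silyl ether triflate 13 (not isolated)
Conditions: HMDS, 80 °C, then evaporation; n-BuLi, THF, −78 to −40 °C; Tf2O, −78 °C; aqueous NaHCO3 work-up
Reagents that add atoms: hexamethyldisilazane, C[Si](C)(C)N[Si](C)(C)C; trifluoromethanesulfonic anhydride, O=S(=O)(OS(=O)(=O)C(F)(F)F)C(F)(F)F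
Why: Bromine–lithium exchange followed by retro-Brook rearrangement moves only the silyl group on the oxygen ortho to lithium onto carbon, so the two phenols are told apart by position: the freed phenoxide is triflated and the remote silyl ether is hydrolysed on work-up.

Step 8
Reactants: 14 2-geranyl-3-hydroxy-5-(methoxymethoxy)-6-(trimethylsilyl)phenyl trifluoromethanesulfonate
Product: 15 2-geranyl-3-(geranyloxy)-5-(methoxymethoxy)-6-(trimethylsilyl)phenyl trifluoromethanesulfonate
Conditions: geranyl bromide, K2CO3, acetone, rt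
Reagents that add atoms: geranyl bromide, CC(C)=CCC/C(C)=C/CBr
Why: Williamson etherification of the only free phenol proceeds under carbonate conditions that the aryl triflate and the C-silyl group should tolerate.

Step 9
Reactants: 16 1-(4-hydroxyphenyl)ethan-1-one
Product: 17 1-[4-(methoxymethoxy)phenyl]ethan-1-one
Conditions: MOMCl, i-Pr2NEt, CH2Cl2, 0 °C to rt
Reagents that add atoms: chloromethyl methyl ether, COCCl
Why: MOM protection of the phenol gives a group that is stable to base, hydride transfer and fluoride.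

Step 10
Reactants: 17 1-[4-(methoxymethoxy)phenyl]ethan-1-one
Product: 18 methyl 3-[4-(methoxymethoxy)phenyl]-3-oxopropanoate
Conditions: NaH, dimethyl carbonate, THF, reflux; AcOH quench
Reagents that add atoms: dimethyl carbonate, COC(=O)OC
Why: Crossed Claisen condensation of the methyl ketone enolate with dimethyl carbonate is driven by formation of the β-keto ester enolate.

Step 11
Reactants: 18 methyl 3-[4-(methoxymethoxy)phenyl]-3-oxopropanoate
Product: 19 methyl (3S)-3-hydroxy-3-[4-(methoxymethoxy)phenyl]propanoate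
Conditions: RuCl(p-cymene)[(S,S)-TsDPEN] (cat.), HCO2H–Et3N (5:2), EtOAc, rt
Reagents that add atoms: none
Why: Noyori–Ikariya asymmetric transfer hydrogenation of the aryl ketone sets the stereocenter, the (S,S)-diamine ligand directing hydride to the face that should give the S carbinol, as for simple aryl ketones.

Step 12
Reactants: 19 methyl (3S)-3-hydroxy-3-[4-(methoxymethoxy)phenyl]propanoate
Product: 20 methyl (3S)-3-[4-(methoxymethoxy)phenyl]-3-[(trimethylsilyl)oxy]propanoate
Conditions: TMSCl, imidazole, CH2Cl2, 0 °C; filtration, used directly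
Reagents that add atoms: chlorotrimethylsilane, C[Si](C)(C)Cl
Why: O-silylation replaces the hydroxyl proton by a fluoride-labile group without touching the stereocenter.

Step 13
Reactants: 15 2-geranyl-3-(geranyloxy)-5-(methoxymethoxy)-6-(trimethylsilyl)phenyl trifluoromethanesulfonate; 20 methyl (3S)-3-[4-(methoxymethoxy)phenyl]-3-[(trimethylsilyl)oxy]propanoate
Product: 25 (2S)-8-geranyl-7-(geranyloxy)-5-(methoxymethoxy)-2-[4-(methoxymethoxy)phenyl]chroman-4-one, via aryne 21 (not isolated), via cesium alkoxide 22 (not isolated), via aryl anion 23 (not isolated), via hemiketal alkoxide 24 (not isolated)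
Conditions: CsF (2.2 equiv), 18-crown-6 (2.2 equiv), 20 (1.2 equiv), THF, 0 °C to rt
Reagents that add atoms: none
Why: Proposed new method: fluoride removes the C-silyl group of 15 with loss of triflate to give aryne 21 and, together with the methoxide released later, cleaves the O–Si bond of 20 to the proton-free cesium alkoxide 22; 22 adds to the aryne, the aryl anion 23 attacks its own ester carbonyl, and hemiketal alkoxide 24 loses methoxide to give chromanone 25. The closest known reaction types are the aryne annulation of salicylate esters to xanthones (phenoxide addition, then intramolecular acylation) and the acyl-alkylation of arynes; the new element is an aliphatic β-silyloxy ester, whose in situ desilylation avoids the O–H proton that would quench the aryl anion to a plain aryl ether. Ring C closes by 6-exo-trig attack of the aryl anion on the ester carbonyl. No new stereocenter is formed: C2 comes from 20 with no bond to it made or broken, and the proton-poor medium at or below room temperature, with methoxide scavenged by silicon, is chosen to hold back retro-aldol and retro-oxa-Michael racemisation. The step needs the oxygen to bond to the aryne carbon next to the C-geranyl carbon (future C8a) and the acyl carbon to the one next to the MOM-oxy carbon (future C4a); the inductively withdrawing C5 oxygen distorts the aryne so that the remote carbon is the more electrophilic and the carbanion develops ortho to oxygen, which should outweigh the weak opposing effects of the C7 alkoxy and C8 alkyl groups.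

Step 14
Reactants: 25 (2S)-8-geranyl-7-(geranyloxy)-5-(methoxymethoxy)-2-[4-(methoxymethoxy)phenyl]chroman-4-one
Product: 27 (2S)-8-geranyl-7-(geranyloxy)-5-hydroxy-2-(4-hydroxyphenyl)chroman-4-one, via bis(trimethylsilyl) ether 26 (not isolated)
Conditions: TMSOTf, 2,2′-bipyridyl, CH2Cl2, 0 °C to rt; then H2O
Reagents that add atoms: none
Why: Buffered silyl triflate cleavage of aryl MOM ethers to silyl ethers, then hydrolysis, avoids the protic acid that could ionise the geranyl aryl ether or cyclise the C-geranyl chain, and does not involve C2.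

**Compound list**

1 | 3,5-bis(benzyloxy)phenol | Oc1cc(OCc2ccccc2)cc(OCc2ccccc2)c1 | starting material
2 | 1,3-bis(benzyloxy)-5-(methoxymethoxy)benzene | COCOc1cc(OCc2ccccc2)cc(OCc2ccccc2)c1 | intermediate
3 | 5-(methoxymethoxy)benzene-1,3-diol | COCOc1cc(O)cc(O)c1 | intermediate
4 | 5-(methoxymethoxy)-1,3-phenylene bis(N,N-diethylcarbamate) | CCN(CC)C(=O)Oc1cc(OCOC)cc(OC(=O)N(CC)CC)c1 | intermediate
5 | [2,6-bis(diethylcarbamoyloxy)-4-(methoxymethoxy)phenyl]lithium | CCN(CC)C(=O)Oc1cc(OCOC)cc(OC(=O)N(CC)CC)c1[Li] | intermediate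
6 | [2,6-bis(diethylcarbamoyloxy)-4-(methoxymethoxy)phenyl]copper | CCN(CC)C(=O)Oc1cc(OCOC)cc(OC(=O)N(CC)CC)c1[Cu] | intermediate
7 | 2-geranyl-5-(methoxymethoxy)-1,3-phenylene bis(N,N-diethylcarbamate) | CCN(CC)C(=O)Oc1cc(OCOC)cc(OC(=O)N(CC)CC)c1C/C=C(\C)CCC=C(C)C | intermediate
8 | 2-geranyl-5-(methoxymethoxy)benzene-1,3-diol | COCOc1cc(O)c(C/C=C(\C)CCC=C(C)C)c(O)c1 | intermediate
9 | 4-bromo-2-geranyl-5-(methoxymethoxy)benzene-1,3-diol | COCOc1cc(O)c(C/C=C(\C)CCC=C(C)C)c(O)c1Br | intermediate
10 | bis(trimethylsilyl) ether of 9 | COCOc1cc(O[Si](C)(C)C)c(C/C=C(\C)CCC=C(C)C)c(O[Si](C)(C)C)c1Br | intermediate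
11 | aryllithium from 10 (lithium in place of bromine) | COCOc1cc(O[Si](C)(C)C)c(C/C=C(\C)CCC=C(C)C)c(O[Si](C)(C)C)c1[Li] | intermediate
12 | lithium 2-geranyl-5-(methoxymethoxy)-6-(trimethylsilyl)-3-[(trimethylsilyl)oxy]phenoxide | [Li+].COCOc1cc(O[Si](C)(C)C)c(C/C=C(\C)CCC=C(C)C)c([O-])c1[Si](C)(C)C | intermediate
13 | 2-geranyl-5-(methoxymethoxy)-6-(trimethylsilyl)-3-[(trimethylsilyl)oxy]phenyl trifluoromethanesulfonate | COCOc1cc(O[Si](C)(C)C)c(C/C=C(\C)CCC=C(C)C)c(OS(=O)(=O)C(F)(F)F)c1[Si](C)(C)C | intermediate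
14 | 2-geranyl-3-hydroxy-5-(methoxymethoxy)-6-(trimethylsilyl)phenyl trifluoromethanesulfonate | COCOc1cc(O)c(C/C=C(\C)CCC=C(C)C)c(OS(=O)(=O)C(F)(F)F)c1[Si](C)(C)C | intermediate
15 | 2-geranyl-3-(geranyloxy)-5-(methoxymethoxy)-6-(trimethylsilyl)phenyl trifluoromethanesulfonate | COCOc1cc(OC/C=C(\C)CCC=C(C)C)c(C/C=C(\C)CCC=C(C)C)c(OS(=O)(=O)C(F)(F)F)c1[Si](C)(C)C | intermediate
16 | 1-(4-hydroxyphenyl)ethan-1-one | CC(=O)c1ccc(O)cc1 | starting material
17 | 1-[4-(methoxymethoxy)phenyl]ethan-1-one | CC(=O)c1ccc(OCOC)cc1 | intermediate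
18 | methyl 3-[4-(methoxymethoxy)phenyl]-3-oxopropanoate | COCOc1ccc(cc1)C(=O)CC(=O)OC | intermediate
19 | methyl (3S)-3-hydroxy-3-[4-(methoxymethoxy)phenyl]propanoate | O[C@H](c1ccc(OCOC)cc1)CC(=O)OC | intermediate
20 | methyl (3S)-3-[4-(methoxymethoxy)phenyl]-3-[(trimethylsilyl)oxy]propanoate | C[Si](C)(C)O[C@H](c1ccc(OCOC)cc1)CC(=O)OC | intermediate
21 | 6-geranyl-5-(geranyloxy)-3-(methoxymethoxy)-1,2-didehydrobenzene (aryne) | COCOC1=CC(OC/C=C(\C)CCC=C(C)C)=C(C/C=C(\C)CCC=C(C)C)C#C1 | intermediate
22 | cesium (1S)-3-methoxy-1-[4-(methoxymethoxy)phenyl]-3-oxopropan-1-olate | [Cs+].[O-][C@H](c1ccc(OCOC)cc1)CC(=O)OC | intermediate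
23 | aryl cesium adduct: the alkoxide oxygen of 22 bonded to the aryne carbon next to C-geranyl, carbanion next to the MOM-oxy carbon | [Cs+].COCOc1cc(OC/C=C(\C)CCC=C(C)C)c(C/C=C(\C)CCC=C(C)C)c(O[C@H](c2ccc(OCOC)cc2)CC(=O)OC)[c-]1 | intermediate
24 | cesium (2S)-8-geranyl-7-(geranyloxy)-4-methoxy-5-(methoxymethoxy)-2-[4-(methoxymethoxy)phenyl]chroman-4-olate (either C4 epimer) | [Cs+].COCOc1cc(OC/C=C(\C)CCC=C(C)C)c(C/C=C(\C)CCC=C(C)C)c2O[C@H](c3ccc(OCOC)cc3)CC([O-])(OC)c12 | intermediate
25 | (2S)-8-geranyl-7-(geranyloxy)-5-(methoxymethoxy)-2-[4-(methoxymethoxy)phenyl]chroman-4-one | CC(C)=CCC/C(C)=C/COc1cc(OCOC)c2c(c1C/C=C(\C)CCC=C(C)C)O[C@H](c1ccc(OCOC)cc1)CC2=O | intermediate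
26 | (2S)-8-geranyl-7-(geranyloxy)-5-[(trimethylsilyl)oxy]-2-{4-[(trimethylsilyl)oxy]phenyl}chroman-4-one | CC(C)=CCC/C(C)=C/COc1cc(O[Si](C)(C)C)c2c(c1C/C=C(\C)CCC=C(C)C)O[C@H](c1ccc(O[Si](C)(C)C)cc1)CC2=O | intermediate
27 | (2S)-8-geranyl-7-(geranyloxy)-5-hydroxy-2-(4-hydroxyphenyl)chroman-4-one (CNP0103685.1) | CC(C)=CCC/C(C)=C/COc1cc(O)c2c(c1C/C=C(\C)CCC=C(C)C)O[C@H](c1ccc(O)cc1)CC2=O | target

**Step count and risks**

Total steps: 14. Longest linear sequence: 10 (steps 1–8, 13, 14).

Steps most likely to fail: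

1. Step 13 (proposed method). What may go wrong: proton transfer to the aryl anion before it cyclises (giving an uncyclised aryl ether); retro-aldol or elimination of the alkoxide; attack at the wrong aryne carbon; or loss of configuration by base-induced ring opening and reclosure of the chromanone. Fallback by known chemistry, setting out from 15 and returning at 25: Heck reaction of 1-bromo-4-(methoxymethoxy)benzene with acrylic acid (Pd(OAc)2, P(o-tol)3, Et3N, DMF, heat) should give (2E)-3-[4-(methoxymethoxy)phenyl]prop-2-enoic acid F1. Treating 15 with F1 and CsF in hot THF, the known insertion of an aryne into the C–O bond of a carboxylic acid (carboxylate addition at the same aryne carbon, then acyl shift), should give (2E)-1-[3-geranyl-4-(geranyloxy)-2-hydroxy-6-(methoxymethoxy)phenyl]-3-[4-(methoxymethoxy)phenyl]prop-2-en-1-one F2. In the basic fluoride medium F2 should close by oxa-Michael addition to racemic 8-geranyl-7-(geranyloxy)-5-(methoxymethoxy)-2-[4-(methoxymethoxy)phenyl]chroman-4-one F3. Preparative chromatography on a chiral stationary phase would then deliver 25.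

2. Step 6. What may go wrong: competing bromination or bromoetherification at the geranyl alkenes, or a second ring bromination. Fallback setting out from 7 and returning at 15, with no halogenating agent: a second directed ortho metalation of 7 (s-BuLi, TMEDA, THF, −78 °C; TMSCl) at either of the two equivalent positions between a carbamate and the MOM ether should give 2-geranyl-5-(methoxymethoxy)-4-(trimethylsilyl)-1,3-phenylene bis(N,N-diethylcarbamate) F4. LiAlH4 should free 2-geranyl-5-(methoxymethoxy)-4-(trimethylsilyl)benzene-1,3-diol F5. Geranyl bromide (1.0 equiv) with K2CO3 should alkylate the phenol remote from silicon, the other being shielded by the silyl group and the C-geranyl chain, to give 2-geranyl-3-(geranyloxy)-5-(methoxymethoxy)-6-(trimethylsilyl)phenol F6. Triflation (Tf2O, pyridine, CH2Cl2, 0 °C) then gives 15.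

3. Step 4. What may go wrong: lithiation straying to a position between a carbamate and the MOM ether, or allylic transposition in the coupling. Fallback setting out from 1 and returning at 7, with the para oxygen carried as a bulky, non-directing silyl ether during the metalation: TIPSCl with imidazole should give [3,5-bis(benzyloxy)phenoxy]tri(propan-2-yl)silane F7. Hydrogenolysis (H2, 10% Pd/C) gives 5-[(triisopropylsilyl)oxy]benzene-1,3-diol F8. Et2NCOCl with K2CO3 gives 5-[(triisopropylsilyl)oxy]-1,3-phenylene bis(N,N-diethylcarbamate) F9. The same metalation and copper-mediated geranylation, now with only the carbamate-flanked site open, gives 2-geranyl-5-[(triisopropylsilyl)oxy]-1,3-phenylene bis(N,N-diethylcarbamate) F10. TBAF in THF frees 2-geranyl-5-hydroxy-1,3-phenylene bis(N,N-diethylcarbamate) F11, and MOMCl with i-Pr2NEt gives 7.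

**Further compounds**

F1 | step 13 | (2E)-3-[4-(methoxymethoxy)phenyl]prop-2-enoic acid | COCOc1ccc(/C=C/C(=O)O)cc1
F2 | step 13 | (2E)-1-[3-geranyl-4-(geranyloxy)-2-hydroxy-6-(methoxymethoxy)phenyl]-3-[4-(methoxymethoxy)phenyl]prop-2-en-1-one | COCOc1ccc(/C=C/C(=O)c2c(O)c(C/C=C(\C)CCC=C(C)C)c(OC/C=C(\C)CCC=C(C)C)cc2OCOC)cc1
F3 | step 13 | racemic 8-geranyl-7-(geranyloxy)-5-(methoxymethoxy)-2-[4-(methoxymethoxy)phenyl]chroman-4-one | CC(C)=CCC/C(C)=C/COc1cc(OCOC)c2c(c1C/C=C(\C)CCC=C(C)C)OC(c1ccc(OCOC)cc1)CC2=O
F4 | step 6 | 2-geranyl-5-(methoxymethoxy)-4-(trimethylsilyl)-1,3-phenylene bis(N,N-diethylcarbamate) | COCOc1cc(OC(=O)N(CC)CC)c(C/C=C(\C)CCC=C(C)C)c(OC(=O)N(CC)CC)c1[Si](C)(C)C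
F5 | step 6 | 2-geranyl-5-(methoxymethoxy)-4-(trimethylsilyl)benzene-1,3-diol | COCOc1cc(O)c(C/C=C(\C)CCC=C(C)C)c(O)c1[Si](C)(C)C
F6 | step 6 | 2-geranyl-3-(geranyloxy)-5-(methoxymethoxy)-6-(trimethylsilyl)phenol | COCOc1cc(OC/C=C(\C)CCC=C(C)C)c(C/C=C(\C)CCC=C(C)C)c(O)c1[Si](C)(C)C
F7 | step 4 | [3,5-bis(benzyloxy)phenoxy]tri(propan-2-yl)silane | CC(C)[Si](Oc1cc(OCc2ccccc2)cc(OCc2ccccc2)c1)(C(C)C)C(C)C
F8 | step 4 | 5-[(triisopropylsilyl)oxy]benzene-1,3-diol | CC(C)[Si](Oc1cc(O)cc(O)c1)(C(C)C)C(C)C
F9 | step 4 | 5-[(triisopropylsilyl)oxy]-1,3-phenylene bis(N,N-diethylcarbamate) | CCN(CC)C(=O)Oc1cc(O[Si](C(C)C)(C(C)C)C(C)C)cc(OC(=O)N(CC)CC)c1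
F10 | step 4 | 2-geranyl-5-[(triisopropylsilyl)oxy]-1,3-phenylene bis(N,N-diethylcarbamate) | CCN(CC)C(=O)Oc1cc(O[Si](C(C)C)(C(C)C)C(C)C)cc(OC(=O)N(CC)CC)c1C/C=C(\C)CCC=C(C)C
F11 | step 4 | 2-geranyl-5-hydroxy-1,3-phenylene bis(N,N-diethylcarbamate) | CCN(CC)C(=O)Oc1cc(O)cc(OC(=O)N(CC)CC)c1C/C=C(\C)CCC=C(C)C
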